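**Retrosynthetic overview**
1. Target 29 comes from its undecabenzyl ether 28 by global hydrogenolysis; the four diaryl ether bonds are then cut one at a time from ring A back to ring E, so the chain is grown E → D → C → B → A.
2. A–O–B: CuI-catalysed O-arylation of hindered phenol 25 with bromide 27. B–O–C: SNAr of phenol 18 on fluoroaldehyde 22. C–O–D: CuI-catalysed O-arylation of phenol 13 with bromoaldehyde 15. After each coupling the CHO group is converted into the next hindered phenol (Baeyer–Villiger oxidation, formate cleavage).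
3. D–O–E is not made by arylation: ring E is built on the ring D oxygen. Aryloxyacetate 7 and the dianion of methyl acetoacetate 8 are joined by an intermolecular Claisen condensation (key C–C bond, C4–C5 of diketo ester 10), and an intramolecular Claisen ring closure with aromatisation gives the phloroglucinol ring (11).
4. Ring order: rings D, C, B and A are bought as benzenes (1, 14, 19, 26); ring E is the only ring formed in the route (step 6).

Assumption: the target has no stereocentre or other stereo-element (it is achiral), so no step needs stereocontrol.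
Assumption: where one step puts on or takes off the same group two or more times (multiple O-benzylation, double fluoride displacement, global debenzylation), the partly converted species are not numbered.

**Step 1**
Reactants: 1 2,4,6-trihydroxybenzaldehyde
Product: 2 2,4-bis(benzyloxy)-6-hydroxybenzaldehyde
Conditions: BnBr (2.1 equiv), K2CO3, DMF, 0 °C → rt
Reagents that add atoms: benzyl bromide, BrCc1ccccc1
Why: Williamson O-benzylation takes the two hydroxyls that are not held in the hydrogen bond to the aldehyde, so one ortho OH stays free; no stereocentre is formed.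

**Step 2**
Reactants: 2 2,4-bis(benzyloxy)-6-hydroxybenzaldehyde; 3 methyl bromoacetate
Product: 4 methyl 2-[3,5-bis(benzyloxy)-2-formylphenoxy]acetate
Conditions: K2CO3, DMF, rt → 40 °C
Reagents that add atoms: none
Why: Williamson ether synthesis (SN2 at the primary α-bromo ester) by the phenoxide, run below the temperature at which the aryloxyacetate would condense onto the aldehyde to a benzofuran; no stereocentre is formed.

**Step 3**
Reactants: 4 methyl 2-[3,5-bis(benzyloxy)-2-formylphenoxy]acetate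
Product: 5 methyl 2-[3,5-bis(benzyloxy)-2-(formyloxy)phenoxy]acetate
Conditions: mCPBA, CH2Cl2, 0 °C → rt
Reagents that add atoms: mCPBA (3-chloroperoxybenzoic acid), OOC(=O)c1cccc(Cl)c1
Why: Baeyer–Villiger oxidation in which the electron-rich trioxygenated aryl group migrates, giving the aryl formate while ester and benzyl ethers are untouched; no stereocentre is formed.

**Step 4**
Reactants: 5 methyl 2-[3,5-bis(benzyloxy)-2-(formyloxy)phenoxy]acetate
Product: 7 methyl 2-[2-(allyloxy)-3,5-bis(benzyloxy)phenoxy]acetate, via hydroxy ester 6 (not isolated)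
Conditions: K2CO3, MeOH/DMF, rt; then allyl bromide, 50 °C
Reagents that add atoms: allyl bromide, C=CCBr
Why: Base-catalysed transesterification removes the formyl group as methyl formate, and the freed phenoxide (its lactone with the neighbouring ester is reopened by methanol) is trapped by Williamson O-allylation; no stereocentre is formed.

**Step 5**
Reactants: 7 methyl 2-[2-(allyloxy)-3,5-bis(benzyloxy)phenoxy]acetate; 8 methyl acetoacetate
Product: 10 methyl 6-[2-(allyloxy)-3,5-bis(benzyloxy)phenoxy]-3,5-dioxohexanoate, via acetoacetate dianion 9 (not isolated)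
Conditions: 8 (2.5 equiv), NaH, THF, 0 °C; n-BuLi, 0 °C; then 7, −78 → 0 °C; 1 M HCl
Reagents that add atoms: none
Why: Crossed Claisen condensation in which the terminal carbanion of the acetoacetate dianion, its most nucleophilic site, is acylated by the aryloxyacetate ester and the product is shielded from further attack as its enolate (the excess dianion serves as base); no stereocentre is formed.

**Step 6**
Reactants: 10 methyl 6-[2-(allyloxy)-3,5-bis(benzyloxy)phenoxy]-3,5-dioxohexanoate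
Product: 11 2-[2-(allyloxy)-3,5-bis(benzyloxy)phenoxy]benzene-1,3,5-triol
Conditions: NaOMe (5 equiv), MeOH, 65 °C; then 1 M HCl
Reagents that add atoms: none
Why: Intramolecular Claisen (Dieckmann-type) condensation in which the aryloxy group acidifies C6 so that its enolate, reached by equilibration in NaOMe/MeOH, attacks the ester carbonyl, and loss of methoxide with enolisation to the aromatic phloroglucinol makes the carbon ring closure irreversible whereas O-acylation to a pyranone is reversible under methoxide; no stereocentre is formed.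

**Step 7**
Reactants: 11 2-[2-(allyloxy)-3,5-bis(benzyloxy)phenoxy]benzene-1,3,5-triol
Product: 12 1-(allyloxy)-2,4-bis(benzyloxy)-6-[2,4,6-tris(benzyloxy)phenoxy]benzene
Conditions: BnBr (3.6 equiv), K2CO3, DMF, rt
Reagents that add atoms: benzyl bromide, BrCc1ccccc1
Why: Threefold Williamson O-benzylation in a dipolar aprotic solvent, which favours O- over C-alkylation of the phloroglucinol ring; no stereocentre is formed.

**Step 8**
Reactants: 12 1-(allyloxy)-2,4-bis(benzyloxy)-6-[2,4,6-tris(benzyloxy)phenoxy]benzene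
Product: 13 2,4-bis(benzyloxy)-6-[2,4,6-tris(benzyloxy)phenoxy]phenol
Conditions: Pd(PPh3)4 (5 mol %), morpholine, THF, rt
Reagents that add atoms: none
Why: Tsuji–Trost deallylation, in which zerovalent palladium ionises the allyl aryl ether to a π-allyl complex that morpholine captures, frees only the ring D phenol and leaves all benzyl ethers; no stereocentre is formed.

**Step 9**
Reactants: 14 4-bromo-2,6-difluorobenzaldehyde
Product: 15 2,6-bis(benzyloxy)-4-bromobenzaldehyde
Conditions: BnOH (2.2 equiv), NaH, THF, 0 → 50 °C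
Reagents that add atoms: benzyl alcohol, OCc1ccccc1
Why: Double SNAr in which both fluorides are ortho to the aldehyde and far better leaving groups than the para bromide, so benzyl oxide replaces only them; no stereocentre is formed.

**Step 10**
Reactants: 13 2,4-bis(benzyloxy)-6-[2,4,6-tris(benzyloxy)phenoxy]phenol; 15 2,6-bis(benzyloxy)-4-bromobenzaldehyde
Product: 16 2,6-bis(benzyloxy)-4-{2,4-bis(benzyloxy)-6-[2,4,6-tris(benzyloxy)phenoxy]phenoxy}benzaldehyde
Conditions: CuI (10 mol %), picolinic acid (20 mol %), K3PO4, DMSO, 90 °C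
Reagents that add atoms: none
Why: Ullmann-type C–O coupling with a CuI/picolinic acid catalyst that tolerates di-ortho-substituted phenols, the bromide being unhindered and activated by the para aldehyde; no stereocentre is formed.

**Step 11**
Reactants: 16 2,6-bis(benzyloxy)-4-{2,4-bis(benzyloxy)-6-[2,4,6-tris(benzyloxy)phenoxy]phenoxy}benzaldehyde
Product: 18 2,6-bis(benzyloxy)-4-{2,4-bis(benzyloxy)-6-[2,4,6-tris(benzyloxy)phenoxy]phenoxy}phenol, via aryl formate 17 (not isolated)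
Conditions: mCPBA (1.1 equiv), CH2Cl2, 0 °C; then K2CO3 (cat.), MeOH/THF, rt
Reagents that add atoms: mCPBA (3-chloroperoxybenzoic acid), OOC(=O)c1cccc(Cl)c1
Why: Dakin-type sequence (Baeyer–Villiger oxidation, then formate methanolysis) in which the 2,6-dialkoxy-4-aryloxyphenyl group migrates faster than the peracid attacks the other rings, turning the aldehyde site into the hindered ring C phenol; no stereocentre is formed.

**Step 12**
Reactants: 19 1,3,5-trifluorobenzene
Product: 20 1,3-bis(benzyloxy)-5-fluorobenzene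
Conditions: BnOH (2.2 equiv), NaH, NMP, rt → 100 °C (sealed)
Reagents that add atoms: benzyl alcohol, OCc1ccccc1
Why: Double SNAr on a ring activated by meta fluorines, stopping at the monofluoride because the third displacement on the electron-rich diether is far slower; no stereocentre is formed.

**Step 13**
Reactants: 20 1,3-bis(benzyloxy)-5-fluorobenzene
Product: 22 2,4-bis(benzyloxy)-6-fluorobenzaldehyde, via iminium salt 21 (not isolated)
Conditions: POCl3, DMF, 0 → 70 °C; then ice/H2O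
Reagents that add atoms: N,N-dimethylformamide, CN(C)C=O; water, O
Why: Vilsmeier–Haack formylation, in which the chloroiminium ion attacks the position para to one benzyloxy group and next to the small fluorine in preference to the crowded position between the two benzyloxy groups (the minor isomer is removed by crystallisation); no stereocentre is formed.

**Step 14**
Reactants: 18 2,6-bis(benzyloxy)-4-{2,4-bis(benzyloxy)-6-[2,4,6-tris(benzyloxy)phenoxy]phenoxy}phenol; 22 2,4-bis(benzyloxy)-6-fluorobenzaldehyde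
Product: 23 2,4-bis(benzyloxy)-6-(2,6-bis(benzyloxy)-4-{2,4-bis(benzyloxy)-6-[2,4,6-tris(benzyloxy)phenoxy]phenoxy}phenoxy)benzaldehyde
Conditions: Cs2CO3, DMSO (degassed), 110 °C
Reagents that add atoms: none
Why: SNAr in which the fluoride is ortho to the aldehyde that stabilises the Meisenheimer adduct and both benzyloxy groups are meta to the reacting carbon, so the caesium phenoxide of 18 displaces it; no stereocentre is formed.

**Step 15**
Reactants: 23 2,4-bis(benzyloxy)-6-(2,6-bis(benzyloxy)-4-{2,4-bis(benzyloxy)-6-[2,4,6-tris(benzyloxy)phenoxy]phenoxy}phenoxy)benzaldehyde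
Product: 25 2,4-bis(benzyloxy)-6-(2,6-bis(benzyloxy)-4-{2,4-bis(benzyloxy)-6-[2,4,6-tris(benzyloxy)phenoxy]phenoxy}phenoxy)phenol, via aryl formate 24 (not isolated)
Conditions: mCPBA (1.1 equiv), CH2Cl2, 0 °C; then K2CO3 (cat.), MeOH/THF, rt
Reagents that add atoms: mCPBA (3-chloroperoxybenzoic acid), OOC(=O)c1cccc(Cl)c1
Why: The same Dakin-type sequence (Baeyer–Villiger aryl migration, then formate methanolysis) converts the ring B aldehyde into the hindered ring B phenol; no stereocentre is formed.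

**Step 16**
Reactants: 26 1-bromo-3,5-difluorobenzene
Product: 27 1,3-bis(benzyloxy)-5-bromobenzene
Conditions: BnOH (2.3 equiv), NaH, NMP, 100 °C
Reagents that add atoms: benzyl alcohol, OCc1ccccc1
Why: Double SNAr of fluoride by benzyl oxide on the meta-halogen-activated ring, bromide being the poorer leaving group and therefore kept; no stereocentre is formed.

**Step 17**
Reactants: 25 2,4-bis(benzyloxy)-6-(2,6-bis(benzyloxy)-4-{2,4-bis(benzyloxy)-6-[2,4,6-tris(benzyloxy)phenoxy]phenoxy}phenoxy)phenol; 27 1,3-bis(benzyloxy)-5-bromobenzene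
Product: 28 1,3-bis(benzyloxy)-5-[2,4-bis(benzyloxy)-6-(2,6-bis(benzyloxy)-4-{2,4-bis(benzyloxy)-6-[2,4,6-tris(benzyloxy)phenoxy]phenoxy}phenoxy)phenoxy]benzene
Conditions: 27 (3 equiv), CuI (20 mol %), picolinic acid (40 mol %), K3PO4, DMSO, 110 °C
Reagents that add atoms: none
Why: Ullmann-type C–O coupling with the same CuI/picolinic acid catalyst for hindered phenols, using the unhindered aryl bromide in excess; no stereocentre is formed.

**Step 18**
Reactants: 28 1,3-bis(benzyloxy)-5-[2,4-bis(benzyloxy)-6-(2,6-bis(benzyloxy)-4-{2,4-bis(benzyloxy)-6-[2,4,6-tris(benzyloxy)phenoxy]phenoxy}phenoxy)phenoxy]benzene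
Product: 29 5-[2,4-dihydroxy-6-(2,6-dihydroxy-4-{2,4-dihydroxy-6-[2,4,6-trihydroxyphenoxy]phenoxy}phenoxy)phenoxy]benzene-1,3-diol
Conditions: H2 (1 atm), 10% Pd/C, THF/MeOH, rt; filtration under argon
Reagents that add atoms: none
Why: Catalytic hydrogenolysis cleaves all eleven benzyl ethers to the free polyphenol and toluene while diaryl ethers are inert; there is no stereocentre to set or preserve.

**Compound list**
1 | 2,4,6-trihydroxybenzaldehyde | O=Cc1c(O)cc(O)cc1O | starting material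
2 | 2,4-bis(benzyloxy)-6-hydroxybenzaldehyde | O=Cc1c(O)cc(OCc2ccccc2)cc1OCc1ccccc1 | intermediate
3 | methyl bromoacetate | COC(=O)CBr | starting material
4 | methyl 2-[3,5-bis(benzyloxy)-2-formylphenoxy]acetate | COC(=O)COc1cc(OCc2ccccc2)cc(OCc2ccccc2)c1C=O | intermediate
5 | methyl 2-[3,5-bis(benzyloxy)-2-(formyloxy)phenoxy]acetate | COC(=O)COc1cc(OCc2ccccc2)cc(OCc2ccccc2)c1OC=O | intermediate
6 | methyl 2-[3,5-bis(benzyloxy)-2-hydroxyphenoxy]acetate | COC(=O)COc1cc(OCc2ccccc2)cc(OCc2ccccc2)c1O | intermediate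
7 | methyl 2-[2-(allyloxy)-3,5-bis(benzyloxy)phenoxy]acetate | COC(=O)COc1cc(OCc2ccccc2)cc(OCc2ccccc2)c1OCC=C | intermediate
8 | methyl acetoacetate | COC(=O)CC(C)=O | starting material
9 | methyl acetoacetate dianion (sodium lithium salt) | COC(=O)[CH-]C(=O)[CH2-].[Na+].[Li+] | intermediate
10 | methyl 6-[2-(allyloxy)-3,5-bis(benzyloxy)phenoxy]-3,5-dioxohexanoate | COC(=O)CC(=O)CC(=O)COc1cc(OCc2ccccc2)cc(OCc2ccccc2)c1OCC=C | intermediate
11 | 2-[2-(allyloxy)-3,5-bis(benzyloxy)phenoxy]benzene-1,3,5-triol | Oc1cc(O)c(Oc2cc(OCc3ccccc3)cc(OCc3ccccc3)c2OCC=C)c(O)c1 | intermediate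
12 | 1-(allyloxy)-2,4-bis(benzyloxy)-6-[2,4,6-tris(benzyloxy)phenoxy]benzene | C=CCOc1c(OCc2ccccc2)cc(OCc2ccccc2)cc1Oc1c(OCc2ccccc2)cc(OCc2ccccc2)cc1OCc1ccccc1 | intermediate
13 | 2,4-bis(benzyloxy)-6-[2,4,6-tris(benzyloxy)phenoxy]phenol | Oc1c(OCc2ccccc2)cc(OCc2ccccc2)cc1Oc1c(OCc2ccccc2)cc(OCc2ccccc2)cc1OCc1ccccc1 | intermediate
14 | 4-bromo-2,6-difluorobenzaldehyde | O=Cc1c(F)cc(Br)cc1F | starting material
15 | 2,6-bis(benzyloxy)-4-bromobenzaldehyde | O=Cc1c(OCc2ccccc2)cc(Br)cc1OCc1ccccc1 | intermediate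
16 | 2,6-bis(benzyloxy)-4-{2,4-bis(benzyloxy)-6-[2,4,6-tris(benzyloxy)phenoxy]phenoxy}benzaldehyde | O=Cc1c(OCc2ccccc2)cc(Oc2c(OCc3ccccc3)cc(OCc3ccccc3)cc2Oc2c(OCc3ccccc3)cc(OCc3ccccc3)cc2OCc2ccccc2)cc1OCc1ccccc1 | intermediate
17 | 2,6-bis(benzyloxy)-4-{2,4-bis(benzyloxy)-6-[2,4,6-tris(benzyloxy)phenoxy]phenoxy}phenyl formate | O=COc1c(OCc2ccccc2)cc(Oc2c(OCc3ccccc3)cc(OCc3ccccc3)cc2Oc2c(OCc3ccccc3)cc(OCc3ccccc3)cc2OCc2ccccc2)cc1OCc1ccccc1 | intermediate
18 | 2,6-bis(benzyloxy)-4-{2,4-bis(benzyloxy)-6-[2,4,6-tris(benzyloxy)phenoxy]phenoxy}phenol | Oc1c(OCc2ccccc2)cc(Oc2c(OCc3ccccc3)cc(OCc3ccccc3)cc2Oc2c(OCc3ccccc3)cc(OCc3ccccc3)cc2OCc2ccccc2)cc1OCc1ccccc1 | intermediate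
19 | 1,3,5-trifluorobenzene | Fc1cc(F)cc(F)c1 | starting material
20 | 1,3-bis(benzyloxy)-5-fluorobenzene | Fc1cc(OCc2ccccc2)cc(OCc2ccccc2)c1 | intermediate
21 | N-[2,4-bis(benzyloxy)-6-fluorobenzylidene]-N-methylmethanaminium chloride | C[N+](C)=Cc1c(F)cc(OCc2ccccc2)cc1OCc1ccccc1.[Cl-] | intermediate
22 | 2,4-bis(benzyloxy)-6-fluorobenzaldehyde | O=Cc1c(F)cc(OCc2ccccc2)cc1OCc1ccccc1 | intermediate
23 | 2,4-bis(benzyloxy)-6-(2,6-bis(benzyloxy)-4-{2,4-bis(benzyloxy)-6-[2,4,6-tris(benzyloxy)phenoxy]phenoxy}phenoxy)benzaldehyde | O=Cc1c(OCc2ccccc2)cc(OCc2ccccc2)cc1Oc1c(OCc2ccccc2)cc(Oc2c(OCc3ccccc3)cc(OCc3ccccc3)cc2Oc2c(OCc3ccccc3)cc(OCc3ccccc3)cc2OCc2ccccc2)cc1OCc1ccccc1 | intermediate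
24 | 2,4-bis(benzyloxy)-6-(2,6-bis(benzyloxy)-4-{2,4-bis(benzyloxy)-6-[2,4,6-tris(benzyloxy)phenoxy]phenoxy}phenoxy)phenyl formate | O=COc1c(OCc2ccccc2)cc(OCc2ccccc2)cc1Oc1c(OCc2ccccc2)cc(Oc2c(OCc3ccccc3)cc(OCc3ccccc3)cc2Oc2c(OCc3ccccc3)cc(OCc3ccccc3)cc2OCc2ccccc2)cc1OCc1ccccc1 | intermediate
25 | 2,4-bis(benzyloxy)-6-(2,6-bis(benzyloxy)-4-{2,4-bis(benzyloxy)-6-[2,4,6-tris(benzyloxy)phenoxy]phenoxy}phenoxy)phenol | Oc1c(OCc2ccccc2)cc(OCc2ccccc2)cc1Oc1c(OCc2ccccc2)cc(Oc2c(OCc3ccccc3)cc(OCc3ccccc3)cc2Oc2c(OCc3ccccc3)cc(OCc3ccccc3)cc2OCc2ccccc2)cc1OCc1ccccc1 | intermediate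
26 | 1-bromo-3,5-difluorobenzene | Fc1cc(F)cc(Br)c1 | starting material
27 | 1,3-bis(benzyloxy)-5-bromobenzene | Brc1cc(OCc2ccccc2)cc(OCc2ccccc2)c1 | intermediate
28 | 1,3-bis(benzyloxy)-5-[2,4-bis(benzyloxy)-6-(2,6-bis(benzyloxy)-4-{2,4-bis(benzyloxy)-6-[2,4,6-tris(benzyloxy)phenoxy]phenoxy}phenoxy)phenoxy]benzene | O(Cc1ccccc1)c1cc(OCc2ccccc2)cc(Oc2c(OCc3ccccc3)cc(OCc3ccccc3)cc2Oc2c(OCc3ccccc3)cc(Oc3c(OCc4ccccc4)cc(OCc4ccccc4)cc3Oc3c(OCc4ccccc4)cc(OCc4ccccc4)cc3OCc3ccccc3)cc2OCc2ccccc2)c1 | intermediate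
29 | 5-[2,4-dihydroxy-6-(2,6-dihydroxy-4-{2,4-dihydroxy-6-[2,4,6-trihydroxyphenoxy]phenoxy}phenoxy)phenoxy]benzene-1,3-diol | Oc1cc(O)cc(Oc2c(O)cc(O)cc2Oc2c(O)cc(Oc3c(O)cc(O)cc3Oc3c(O)cc(O)cc3O)cc2O)c1 | target

**Step count and weak points**
Total: 18 steps. Longest linear sequence: 14 steps (1–8, 10, 11, 14, 15, 17, 18); compounds 15, 22 and 27 are made in side branches of 1, 2 and 1 steps.

The step most likely to fail is step 6. Diketo ester 10 can close through oxygen to a 4-hydroxy-2-pyranone, or be cut by retro-Claisen cleavage, instead of closing through carbon to the phloroglucinol ring. The fallback sets out from 1, drops the ring construction and comes back at 13. Exhaustive benzylation of 1 (BnBr, K2CO3, DMF, 60 °C) gives 2,4,6-tris(benzyloxy)benzaldehyde F1. mCPBA converts it into 2,4,6-tris(benzyloxy)phenyl formate F2, and K2CO3 in MeOH gives 2,4,6-tris(benzyloxy)phenol F3. SNAr of this phenol on fluoroaldehyde 22 (Cs2CO3, DMSO, 110 °C) gives 2,4-bis(benzyloxy)-6-[2,4,6-tris(benzyloxy)phenoxy]benzaldehyde F4. mCPBA then gives 2,4-bis(benzyloxy)-6-[2,4,6-tris(benzyloxy)phenoxy]phenyl formate F5, whose methanolysis is phenol 13.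

The second is step 10. Phenol 13 carries a benzyloxy group and a bulky aryloxy group on both sides of the OH and may not bind to copper. The fallback sets out from 13 and comes back at 16 without a metal. The phenoxide (K2CO3, DMF, 0 °C → rt) displaces the para fluoride of commercial 2,4,6-trifluorobenzaldehyde, the least hindered of the three activated positions, to give 4-{2,4-bis(benzyloxy)-6-[2,4,6-tris(benzyloxy)phenoxy]phenoxy}-2,6-difluorobenzaldehyde F6. Two equivalents of sodium benzyl oxide (BnOH, NaH, THF, 0 °C → rt) then replace the two fluorides ortho to the aldehyde and give 16.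

The third is step 17. Here the hindered phenol 25 meets an electron-rich, unactivated bromide on the most advanced material. The fallback sets out from 25 and ends at 29, using a ring A partner with an activating group that is removed afterwards. Coupling of 25 with the activated bromoaldehyde 15 under the conditions already proven in step 10 gives 2,6-bis(benzyloxy)-4-[2,4-bis(benzyloxy)-6-(2,6-bis(benzyloxy)-4-{2,4-bis(benzyloxy)-6-[2,4,6-tris(benzyloxy)phenoxy]phenoxy}phenoxy)phenoxy]benzaldehyde F7. Pinnick oxidation (NaClO2, NaH2PO4, 2-methyl-2-butene, t-BuOH/THF/H2O) gives 2,6-bis(benzyloxy)-4-[2,4-bis(benzyloxy)-6-(2,6-bis(benzyloxy)-4-{2,4-bis(benzyloxy)-6-[2,4,6-tris(benzyloxy)phenoxy]phenoxy}phenoxy)phenoxy]benzoic acid F8. Hydrogenolysis (H2, Pd/C) gives 4-[2,4-dihydroxy-6-(2,6-dihydroxy-4-{2,4-dihydroxy-6-[2,4,6-trihydroxyphenoxy]phenoxy}phenoxy)phenoxy]-2,6-dihydroxybenzoic acid F9. This 2,6-dihydroxybenzoic acid loses CO2 on warming in degassed water (90–100 °C, argon) to give 29.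

**Further compounds**
F1 | step 6 | 2,4,6-tris(benzyloxy)benzaldehyde | O=Cc1c(OCc2ccccc2)cc(OCc2ccccc2)cc1OCc1ccccc1
F2 | step 6 | 2,4,6-tris(benzyloxy)phenyl formate | O=COc1c(OCc2ccccc2)cc(OCc2ccccc2)cc1OCc1ccccc1
F3 | step 6 | 2,4,6-tris(benzyloxy)phenol | Oc1c(OCc2ccccc2)cc(OCc2ccccc2)cc1OCc1ccccc1
F4 | step 6 | 2,4-bis(benzyloxy)-6-[2,4,6-tris(benzyloxy)phenoxy]benzaldehyde | O=Cc1c(OCc2ccccc2)cc(OCc2ccccc2)cc1Oc1c(OCc2ccccc2)cc(OCc2ccccc2)cc1OCc1ccccc1
F5 | step 6 | 2,4-bis(benzyloxy)-6-[2,4,6-tris(benzyloxy)phenoxy]phenyl formate | O=COc1c(OCc2ccccc2)cc(OCc2ccccc2)cc1Oc1c(OCc2ccccc2)cc(OCc2ccccc2)cc1OCc1ccccc1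
F6 | step 10 | 4-{2,4-bis(benzyloxy)-6-[2,4,6-tris(benzyloxy)phenoxy]phenoxy}-2,6-difluorobenzaldehyde | O=Cc1c(F)cc(Oc2c(OCc3ccccc3)cc(OCc3ccccc3)cc2Oc2c(OCc3ccccc3)cc(OCc3ccccc3)cc2OCc2ccccc2)cc1F
F7 | step 17 | 2,6-bis(benzyloxy)-4-[2,4-bis(benzyloxy)-6-(2,6-bis(benzyloxy)-4-{2,4-bis(benzyloxy)-6-[2,4,6-tris(benzyloxy)phenoxy]phenoxy}phenoxy)phenoxy]benzaldehyde | O=Cc1c(OCc2ccccc2)cc(Oc2c(OCc3ccccc3)cc(OCc3ccccc3)cc2Oc2c(OCc3ccccc3)cc(Oc3c(OCc4ccccc4)cc(OCc4ccccc4)cc3Oc3c(OCc4ccccc4)cc(OCc4ccccc4)cc3OCc3ccccc3)cc2OCc2ccccc2)cc1OCc1ccccc1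
F8 | step 17 | 2,6-bis(benzyloxy)-4-[2,4-bis(benzyloxy)-6-(2,6-bis(benzyloxy)-4-{2,4-bis(benzyloxy)-6-[2,4,6-tris(benzyloxy)phenoxy]phenoxy}phenoxy)phenoxy]benzoic acid | OC(=O)c1c(OCc2ccccc2)cc(Oc2c(OCc3ccccc3)cc(OCc3ccccc3)cc2Oc2c(OCc3ccccc3)cc(Oc3c(OCc4ccccc4)cc(OCc4ccccc4)cc3Oc3c(OCc4ccccc4)cc(OCc4ccccc4)cc3OCc3ccccc3)cc2OCc2ccccc2)cc1OCc1ccccc1
F9 | step 17 | 4-[2,4-dihydroxy-6-(2,6-dihydroxy-4-{2,4-dihydroxy-6-[2,4,6-trihydroxyphenoxy]phenoxy}phenoxy)phenoxy]-2,6-dihydroxybenzoic acid | OC(=O)c1c(O)cc(Oc2c(O)cc(O)cc2Oc2c(O)cc(Oc3c(O)cc(O)cc3Oc3c(O)cc(O)cc3O)cc2O)cc1O
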